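Both pyranone rings are cut at C2–C3, which turns the target into a biaryl carrying two phloroglucinol-derived acetophenones. Each ring has its acetyl carbon ortho to the phenolic oxygen destined to become O1, and in the apigenin unit that oxygen is the one beside the C8–aryl bond. An aroyl group parked on it can therefore be handed to the acetyl methyl carbon through a six-membered transition state. One base treatment of the bis(aryl ester) performs both O-to-C acyl shifts, forging both C2–C3 bonds and baring the two ring-forming phenols. The remaining five phenols travel as allyl ethers, inert to the acid that later closes the rings, so only the correct oxygen can cyclise.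

Key step: step 9

Remark: the target SMILES defines no stereocentre and no configuration for the biaryl axis, so none is controlled; 1,1-diethoxy-3-methylbut-2-ene and 4-(prop-2-enyloxy)benzoyl chloride are taken as catalogue compounds.

Step 1
Reactants: 1 methyl 4-hydroxy-3-iodobenzoate; 2 1,1-diethoxy-3-methylbut-2-ene
Product: 3 methyl 8-iodo-2,2-dimethyl-2H-chromene-6-carboxylate
Conditions: 3-picoline (0.5 equiv), p-xylene, 140 °C, EtOH distilled off
Reagents that add atoms: none
Why: Base-catalysed chromenylation of a phenol with an enal acetal (ortho C-alkylation by the acetal carbon, loss of ethanol to an ortho-quinone methide, oxa-6π electrocyclisation) is a known one-step route to 2,2-dimethyl-2H-chromenes from phenols with electron-withdrawing para groups, and since C5 of 1 is the only free ortho position the pyran ring can fuse only there, leaving iodine at the future C8.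

Step 2
Reactants: 3 methyl 8-iodo-2,2-dimethyl-2H-chromene-6-carboxylate
Product: 4 methyl 2,2-dimethyl-8-(4,4,5,5-tetramethyl-1,3,2-dioxaborolan-2-yl)-2H-chromene-6-carboxylate
Conditions: bis(pinacolato)diboron, PdCl2(dppf) (5 mol%), KOAc, 1,4-dioxane, 90 °C
Reagents that add atoms: bis(pinacolato)diboron, CC1(C)OB(OC1(C)C)B1OC(C)(C)C(C)(C)O1
Why: Miyaura borylation of an aryl iodide, in which KOAc is too weak a base to touch the methyl ester or to promote biaryl homocoupling and the chromene alkene should not be engaged by the catalyst.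

Step 3
Reactants: 5 1-(2,4,6-trihydroxyphenyl)ethanone
Product: 6 1-[2-hydroxy-4,6-bis(prop-2-enyloxy)phenyl]ethanone
Conditions: allyl bromide (2.1 equiv), K2CO3 (2.2 equiv), acetone, reflux
Reagents that add atoms: allyl bromide, C=CCBr
Why: Williamson etherification in which the 4-hydroxyl and one ortho hydroxyl are alkylated while the last ortho hydroxyl, held in a strong hydrogen bond to the acetyl carbonyl, should stay free, as is usual for this ketone with two equivalents of an alkyl halide.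

Step 4
Reactants: 6 1-[2-hydroxy-4,6-bis(prop-2-enyloxy)phenyl]ethanone
Product: 7 1-[2-hydroxy-3-iodo-4,6-bis(prop-2-enyloxy)phenyl]ethanone
Conditions: N-iodosuccinimide (1.05 equiv), MeCN, 0 °C to rt, dark
Reagents that add atoms: N-iodosuccinimide, O=C1CCC(=O)N1I
Why: Electrophilic aromatic iodination, in which the open position between the chelated hydroxyl and an allyloxy group (C3) should be attacked in preference to the one between two allyloxy groups, the pattern established for 2-hydroxy-4,6-dialkoxyacetophenones, while the electron-rich ring reacts far faster than the allyl alkenes.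

Step 5
Reactants: 4 methyl 2,2-dimethyl-8-(4,4,5,5-tetramethyl-1,3,2-dioxaborolan-2-yl)-2H-chromene-6-carboxylate; 7 1-[2-hydroxy-3-iodo-4,6-bis(prop-2-enyloxy)phenyl]ethanone
Product: 8 methyl 8-[3-acetyl-2-hydroxy-4,6-bis(prop-2-enyloxy)phenyl]-2,2-dimethyl-2H-chromene-6-carboxylate
Conditions: Pd(OAc)2 (5 mol%), SPhos (10 mol%), K3PO4 (3 equiv), toluene/H2O 10:1, 90 °C, degassed
Reagents that add atoms: none
Why: Suzuki–Miyaura coupling with a dialkylbiarylphosphine ligand suited to tri-ortho-substituted biaryls, in which the iodophenol couples as its phenoxide, oxidative addition into the C–I bond should outpace ionisation of the allyl ethers in an alcohol-free medium, and the new bond joins chromene C8 to the carbon next to the free hydroxyl.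

Step 6
Reactants: 8 methyl 8-[3-acetyl-2-hydroxy-4,6-bis(prop-2-enyloxy)phenyl]-2,2-dimethyl-2H-chromene-6-carboxylate
Product: 9 8-[3-acetyl-2-hydroxy-4,6-bis(prop-2-enyloxy)phenyl]-2,2-dimethyl-2H-chromene-6-carboxylic acid
Conditions: LiOH·H2O (4 equiv), THF/MeOH/H2O 3:1:1, 45 °C; then 1 M HCl to pH 3
Reagents that add atoms: lithium hydroxide, [Li+].[OH-]
Why: Saponification of a methyl benzoate, placed before either aryl ester exists because hydroxide would cleave those first, with allyl ethers, ketone and chromene inert to LiOH.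

Step 7
Reactants: 9 8-[3-acetyl-2-hydroxy-4,6-bis(prop-2-enyloxy)phenyl]-2,2-dimethyl-2H-chromene-6-carboxylic acid; 6 1-[2-hydroxy-4,6-bis(prop-2-enyloxy)phenyl]ethanone
Product: 10 2-acetyl-3,5-bis(prop-2-enyloxy)phenyl 8-[3-acetyl-2-hydroxy-4,6-bis(prop-2-enyloxy)phenyl]-2,2-dimethyl-2H-chromene-6-carboxylate
Conditions: EDC·HCl (1.5 equiv), DMAP (0.3 equiv), 6 (2 equiv), CH2Cl2, 0 °C to rt, 9 added slowly
Reagents that add atoms: none
Why: Steglich carbodiimide esterification, in which both phenols present are hydrogen-bonded to an acetyl group but that of 9 is also shielded on its other side by the twisted chromenyl ring, so the less hindered phenol of 6, kept in excess, should capture the acylpyridinium ion.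

Step 8
Reactants: 10 2-acetyl-3,5-bis(prop-2-enyloxy)phenyl 8-[3-acetyl-2-hydroxy-4,6-bis(prop-2-enyloxy)phenyl]-2,2-dimethyl-2H-chromene-6-carboxylate; 11 4-(prop-2-enyloxy)benzoyl chloride
Product: 12 2-acetyl-3,5-bis(prop-2-enyloxy)phenyl 8-{3-acetyl-4,6-bis(prop-2-enyloxy)-2-[4-(prop-2-enyloxy)benzoyloxy]phenyl}-2,2-dimethyl-2H-chromene-6-carboxylate
Conditions: 11 (1.8 equiv), Et3N (3 equiv), DMAP (0.2 equiv), CH2Cl2, 0 °C to 40 °C
Reagents that add atoms: none
Why: DMAP-catalysed acylation of a hindered phenol with an acid chloride, in which 10 offers a single nucleophilic site and Et3N cannot enolise either acetyl group, so no acyl shift should start before the key step.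

Step 9
Reactants: 12 2-acetyl-3,5-bis(prop-2-enyloxy)phenyl 8-{3-acetyl-4,6-bis(prop-2-enyloxy)-2-[4-(prop-2-enyloxy)benzoyloxy]phenyl}-2,2-dimethyl-2H-chromene-6-carboxylate
Product: 13 1-[2-hydroxy-4,6-bis(prop-2-enyloxy)phenyl]-3-(8-{2-hydroxy-3-[3-oxo-3-(4-prop-2-enyloxyphenyl)propanoyl]-4,6-bis(prop-2-enyloxy)phenyl}-2,2-dimethyl-2H-chromen-6-yl)propane-1,3-dione
Conditions: LiN(SiMe3)2 (7 equiv), THF, −78 °C to 0 °C; AcOH quench
Reagents that add atoms: none
Why: LiN(SiMe3)2 converts both acetyl groups into lithium enolates, and each enolate carbon attacks the ester carbonyl on its ortho oxygen through a six-membered cyclic tetrahedral intermediate that collapses to a phenoxide and a 1,3-diketone, which the excess base deprotonates at once so that neither shift can revert. This is the Baker–Venkataraman rearrangement, an intramolecular Claisen condensation, run at two sites of one molecule. No ring survives the step and no stereocentre is formed; the two bonds made are C2–C3 of the chromone and C2–C3 of the apigenin unit. Site selectivity is built in, since each enolate reaches its own ester through a six-membered array while the other ester could be reached only through a macrocycle, and intramolecular delivery should overcome the crowding at the acetyl group lying between an allyloxy group and the aroyloxy group next to the biaryl bond. Because the 4-(prop-2-enyloxy)benzoyl group sits on the oxygen beside the biaryl bond, the phenol freed there is the one that must become O1, which fixes the 8-aryl pattern. Allyl ethers, the chromene and the biaryl should be inert to the amide base at low temperature.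

Step 10
Reactants: 13 1-[2-hydroxy-4,6-bis(prop-2-enyloxy)phenyl]-3-(8-{2-hydroxy-3-[3-oxo-3-(4-prop-2-enyloxyphenyl)propanoyl]-4,6-bis(prop-2-enyloxy)phenyl}-2,2-dimethyl-2H-chromen-6-yl)propane-1,3-dione
Product: 14 8-{6-[4-oxo-5,7-bis(prop-2-enyloxy)-4H-chromen-2-yl]-2,2-dimethyl-2H-chromen-8-yl}-5,7-bis(prop-2-enyloxy)-2-[4-(prop-2-enyloxy)phenyl]-4H-chromen-4-one
Conditions: conc. HCl (cat.), MeOH/THF 1:1, 55 °C
Reagents that add atoms: none
Why: Acid-catalysed cyclodehydration of o-hydroxyaryl 1,3-diketones to 4-pyranones (6-exo-trig hemiketal formation, then loss of water), in which each diketone has exactly one free phenol because allyl ethers do not cleave in acid, which locks the 8-aryl connectivity of the apigenin unit, and dilute methanolic HCl is tolerated by 2,2-dimethyl-2H-chromenes.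

Step 11
Reactants: 14 8-{6-[4-oxo-5,7-bis(prop-2-enyloxy)-4H-chromen-2-yl]-2,2-dimethyl-2H-chromen-8-yl}-5,7-bis(prop-2-enyloxy)-2-[4-(prop-2-enyloxy)phenyl]-4H-chromen-4-one
Product: 15 8-[6-(5,7-dihydroxy-4-oxo-4H-chromen-2-yl)-2,2-dimethyl-2H-chromen-8-yl]-5,7-dihydroxy-2-(4-hydroxyphenyl)-4H-chromen-4-one (CNP0135272.0)
Conditions: Pd(PPh3)4 (15 mol%), morpholine (15 equiv), THF, rt, degassed; dilute citric acid work-up
Reagents that add atoms: none
Why: Tsuji–Trost-type allyl transfer from aryl allyl ethers to morpholine through π-allyl complexes of zerovalent palladium, in which the five primary allyl ethers ionise readily whereas the ring C–O bond of the chromene is a hindered tertiary endocyclic allylic ether lying near the nodal plane of its alkene and should not ionise at room temperature.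

Compound list
1 | methyl 4-hydroxy-3-iodobenzoate | COC(=O)c1ccc(O)c(I)c1 | starting material
2 | 1,1-diethoxy-3-methylbut-2-ene | CCOC(OCC)C=C(C)C | starting material
3 | methyl 8-iodo-2,2-dimethyl-2H-chromene-6-carboxylate | COC(=O)c1cc(I)c2OC(C)(C)C=Cc2c1 | intermediate
4 | methyl 2,2-dimethyl-8-(4,4,5,5-tetramethyl-1,3,2-dioxaborolan-2-yl)-2H-chromene-6-carboxylate | COC(=O)c1cc(B3OC(C)(C)C(C)(C)O3)c2OC(C)(C)C=Cc2c1 | intermediate
5 | 1-(2,4,6-trihydroxyphenyl)ethanone | CC(=O)c1c(O)cc(O)cc1O | starting material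
6 | 1-[2-hydroxy-4,6-bis(prop-2-enyloxy)phenyl]ethanone | CC(=O)c1c(O)cc(OCC=C)cc1OCC=C | intermediate
7 | 1-[2-hydroxy-3-iodo-4,6-bis(prop-2-enyloxy)phenyl]ethanone | CC(=O)c1c(O)c(I)c(OCC=C)cc1OCC=C | intermediate
8 | methyl 8-[3-acetyl-2-hydroxy-4,6-bis(prop-2-enyloxy)phenyl]-2,2-dimethyl-2H-chromene-6-carboxylate | COC(=O)c1cc(-c3c(O)c(C(C)=O)c(OCC=C)cc3OCC=C)c2OC(C)(C)C=Cc2c1 | intermediate
9 | 8-[3-acetyl-2-hydroxy-4,6-bis(prop-2-enyloxy)phenyl]-2,2-dimethyl-2H-chromene-6-carboxylic acid | OC(=O)c1cc(-c3c(O)c(C(C)=O)c(OCC=C)cc3OCC=C)c2OC(C)(C)C=Cc2c1 | intermediate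
10 | 2-acetyl-3,5-bis(prop-2-enyloxy)phenyl 8-[3-acetyl-2-hydroxy-4,6-bis(prop-2-enyloxy)phenyl]-2,2-dimethyl-2H-chromene-6-carboxylate | CC(=O)c1c(OCC=C)cc(OCC=C)cc1OC(=O)c1cc(-c3c(O)c(C(C)=O)c(OCC=C)cc3OCC=C)c2OC(C)(C)C=Cc2c1 | intermediate
11 | 4-(prop-2-enyloxy)benzoyl chloride | C=CCOc1ccc(C(=O)Cl)cc1 | starting material
12 | 2-acetyl-3,5-bis(prop-2-enyloxy)phenyl 8-{3-acetyl-4,6-bis(prop-2-enyloxy)-2-[4-(prop-2-enyloxy)benzoyloxy]phenyl}-2,2-dimethyl-2H-chromene-6-carboxylate | CC(=O)c1c(OCC=C)cc(OCC=C)cc1OC(=O)c1cc(-c3c(OC(=O)c4ccc(OCC=C)cc4)c(C(C)=O)c(OCC=C)cc3OCC=C)c2OC(C)(C)C=Cc2c1 | intermediate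
13 | 1-[2-hydroxy-4,6-bis(prop-2-enyloxy)phenyl]-3-(8-{2-hydroxy-3-[3-oxo-3-(4-prop-2-enyloxyphenyl)propanoyl]-4,6-bis(prop-2-enyloxy)phenyl}-2,2-dimethyl-2H-chromen-6-yl)propane-1,3-dione | C=CCOc1cc(OCC=C)c(C(=O)CC(=O)c2cc(-c3c(O)c(C(=O)CC(=O)c4ccc(OCC=C)cc4)c(OCC=C)cc3OCC=C)c3OC(C)(C)C=Cc3c2)c(O)c1 | intermediate
14 | 8-{6-[4-oxo-5,7-bis(prop-2-enyloxy)-4H-chromen-2-yl]-2,2-dimethyl-2H-chromen-8-yl}-5,7-bis(prop-2-enyloxy)-2-[4-(prop-2-enyloxy)phenyl]-4H-chromen-4-one | CC1(C)C=Cc2cc(-c3cc(=O)c4c(OCC=C)cc(OCC=C)cc4o3)cc(-c3c(OCC=C)cc(OCC=C)c4c(=O)cc(-c5ccc(OCC=C)cc5)oc34)c2O1 | intermediate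
15 | 8-[6-(5,7-dihydroxy-4-oxo-4H-chromen-2-yl)-2,2-dimethyl-2H-chromen-8-yl]-5,7-dihydroxy-2-(4-hydroxyphenyl)-4H-chromen-4-one | CC1(C)C=Cc2cc(-c3cc(=O)c4c(O)cc(O)cc4o3)cc(-c3c(O)cc(O)c4c(=O)cc(-c5ccc(O)cc5)oc34)c2O1 | target

Total step count: 11.
Longest linear sequence: 9 steps (1 → 3 → 4 → 8 → 9 → 10 → 12 → 13 → 14 → 15; the branch from 5 through 6 and 7 is equally long).

Steps most likely to fail

Step 9. Acyl transfer at the doubly flanked acetyl group of the apigenin-forming ring may be slow, so that attack of the amide base on the aryl esters or intermolecular ester exchange competes before both shifts are complete. The fallback separates the two shifts and closes the hindered ring first; it sets out from 8 and comes back at 14. Compound 8 is aroylated with 11 (Et3N, DMAP, CH2Cl2) to methyl 8-{3-acetyl-4,6-bis(prop-2-enyloxy)-2-[4-(prop-2-enyloxy)benzoyloxy]phenyl}-2,2-dimethyl-2H-chromene-6-carboxylate F1. A single Baker–Venkataraman shift, which can be forced (KOtBu or LiN(SiMe3)2, THF, up to rt) because the only other ester is a methyl ester, should give methyl 8-{2-hydroxy-3-[3-oxo-3-(4-prop-2-enyloxyphenyl)propanoyl]-4,6-bis(prop-2-enyloxy)phenyl}-2,2-dimethyl-2H-chromene-6-carboxylate F2. Catalytic HCl in MeOH/THF closes it to methyl 2,2-dimethyl-8-{4-oxo-5,7-bis(prop-2-enyloxy)-2-[4-(prop-2-enyloxy)phenyl]-4H-chromen-8-yl}-2H-chromene-6-carboxylate F3, and LiOH in aqueous THF gives 2,2-dimethyl-8-{4-oxo-5,7-bis(prop-2-enyloxy)-2-[4-(prop-2-enyloxy)phenyl]-4H-chromen-8-yl}-2H-chromene-6-carboxylic acid F4. Esterification with 6 (EDC·HCl, DMAP), now with no competing phenol, gives 2-acetyl-3,5-bis(prop-2-enyloxy)phenyl 2,2-dimethyl-8-{4-oxo-5,7-bis(prop-2-enyloxy)-2-[4-(prop-2-enyloxy)phenyl]-4H-chromen-8-yl}-2H-chromene-6-carboxylate F5. The second, unhindered shift (LiN(SiMe3)2, THF) gives 1-[2-hydroxy-4,6-bis(prop-2-enyloxy)phenyl]-3-(2,2-dimethyl-8-{4-oxo-5,7-bis(prop-2-enyloxy)-2-[4-(prop-2-enyloxy)phenyl]-4H-chromen-8-yl}-2H-chromen-6-yl)propane-1,3-dione F6, and the acid treatment of step 10 then delivers 14.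

Step 5. Protodeboronation of 4 and palladium-mediated loss of allyl groups in hot aqueous base may outrun transmetalation onto the crowded, phenoxide-bearing arylpalladium species. The fallback is a base-free, water-free Negishi coupling on the masked phenol; it sets out from 3 and 7 and comes back at 8. Compound 7 is capped (MOMCl, NaH, DMF, 0 °C) as 1-[3-iodo-2-(methoxymethoxy)-4,6-bis(prop-2-enyloxy)phenyl]ethanone F7. Compound 3 is converted by zinc insertion (Zn dust, LiCl, THF, 40 °C) into [6-(methoxycarbonyl)-2,2-dimethyl-2H-chromen-8-yl]zinc iodide F8. Coupling of the two (Pd(OAc)2, SPhos, THF, 50 °C) should give methyl 8-[3-acetyl-2-(methoxymethoxy)-4,6-bis(prop-2-enyloxy)phenyl]-2,2-dimethyl-2H-chromene-6-carboxylate F9. Its acetal, activated by the ortho carbonyl, is removed with catalytic HCl in MeOH at rt to give 8.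

Step 1. Ortho C–C bond formation on the electron-poor iodophenol may be too slow, so that the acetal decomposes thermally before the chromene forms. The fallback is the propargyl ether route; it sets out from 1 and comes back at 3. Compound 1 is O-alkylated with 3-chloro-3-methylbut-1-yne (K2CO3, KI, CuCl cat., acetone, 60 °C) to methyl 3-iodo-4-[(2-methylbut-3-yn-2-yl)oxy]benzoate F10. Heating in N,N-diethylaniline at 185 °C (aryl propargyl ether Claisen rearrangement, 1,5-hydrogen shift, oxa-6π electrocyclisation) should give 3.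

Further compounds
F1 | step 9 | methyl 8-{3-acetyl-4,6-bis(prop-2-enyloxy)-2-[4-(prop-2-enyloxy)benzoyloxy]phenyl}-2,2-dimethyl-2H-chromene-6-carboxylate | COC(=O)c1cc(-c3c(OC(=O)c4ccc(OCC=C)cc4)c(C(C)=O)c(OCC=C)cc3OCC=C)c2OC(C)(C)C=Cc2c1
F2 | step 9 | methyl 8-{2-hydroxy-3-[3-oxo-3-(4-prop-2-enyloxyphenyl)propanoyl]-4,6-bis(prop-2-enyloxy)phenyl}-2,2-dimethyl-2H-chromene-6-carboxylate | COC(=O)c1cc(-c3c(O)c(C(=O)CC(=O)c4ccc(OCC=C)cc4)c(OCC=C)cc3OCC=C)c2OC(C)(C)C=Cc2c1
F3 | step 9 | methyl 2,2-dimethyl-8-{4-oxo-5,7-bis(prop-2-enyloxy)-2-[4-(prop-2-enyloxy)phenyl]-4H-chromen-8-yl}-2H-chromene-6-carboxylate | COC(=O)c1cc(-c3c(OCC=C)cc(OCC=C)c4c(=O)cc(-c5ccc(OCC=C)cc5)oc34)c2OC(C)(C)C=Cc2c1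
F4 | step 9 | 2,2-dimethyl-8-{4-oxo-5,7-bis(prop-2-enyloxy)-2-[4-(prop-2-enyloxy)phenyl]-4H-chromen-8-yl}-2H-chromene-6-carboxylic acid | OC(=O)c1cc(-c3c(OCC=C)cc(OCC=C)c4c(=O)cc(-c5ccc(OCC=C)cc5)oc34)c2OC(C)(C)C=Cc2c1
F5 | step 9 | 2-acetyl-3,5-bis(prop-2-enyloxy)phenyl 2,2-dimethyl-8-{4-oxo-5,7-bis(prop-2-enyloxy)-2-[4-(prop-2-enyloxy)phenyl]-4H-chromen-8-yl}-2H-chromene-6-carboxylate | CC(=O)c1c(OCC=C)cc(OCC=C)cc1OC(=O)c1cc(-c3c(OCC=C)cc(OCC=C)c4c(=O)cc(-c5ccc(OCC=C)cc5)oc34)c2OC(C)(C)C=Cc2c1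
F6 | step 9 | 1-[2-hydroxy-4,6-bis(prop-2-enyloxy)phenyl]-3-(2,2-dimethyl-8-{4-oxo-5,7-bis(prop-2-enyloxy)-2-[4-(prop-2-enyloxy)phenyl]-4H-chromen-8-yl}-2H-chromen-6-yl)propane-1,3-dione | C=CCOc1cc(OCC=C)c(C(=O)CC(=O)c2cc(-c3c(OCC=C)cc(OCC=C)c4c(=O)cc(-c5ccc(OCC=C)cc5)oc34)c3OC(C)(C)C=Cc3c2)c(O)c1
F7 | step 5 | 1-[3-iodo-2-(methoxymethoxy)-4,6-bis(prop-2-enyloxy)phenyl]ethanone | CC(=O)c1c(OCOC)c(I)c(OCC=C)cc1OCC=C
F8 | step 5 | [6-(methoxycarbonyl)-2,2-dimethyl-2H-chromen-8-yl]zinc iodide | COC(=O)c1cc([Zn]I)c2OC(C)(C)C=Cc2c1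
F9 | step 5 | methyl 8-[3-acetyl-2-(methoxymethoxy)-4,6-bis(prop-2-enyloxy)phenyl]-2,2-dimethyl-2H-chromene-6-carboxylate | COC(=O)c1cc(-c3c(OCOC)c(C(C)=O)c(OCC=C)cc3OCC=C)c2OC(C)(C)C=Cc2c1
F10 | step 1 | methyl 3-iodo-4-[(2-methylbut-3-yn-2-yl)oxy]benzoate | COC(=O)c1ccc(OC(C)(C)C#C)c(I)c1
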